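The benzofuran is disconnected at its furan C2–C3 bond. In the target, furan C2 (bonded to O1 and the anisyl ring) and C3 (bonded to benzo carbon C3a) correspond to the OCH2 carbon of a 4-methoxybenzyl ether and an ortho formyl carbon, a 1,5-relationship. A Norrish–Yang photocyclisation (δ-hydrogen abstraction, then 1,5-biradical coupling) forms C2–C3 and closes the furan ring in one operation; dehydration then aromatises it. The precursor is methyl 3-formyl-4-[(4-methoxyphenyl)methoxy]benzoate. Its photoinert ester is later turned into the aldehyde that carries the flavanone, which is closed enantioselectively by thiourea-catalysed oxa-Michael addition of an ester-activated alkylidene.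

Key step: step 2

Assumption: the flavanone centre of the target is 2S (O1 > aryl > C3 > H). The cinchona thiourea of step 8 exists in quinine- and quinidine-derived pseudoenantiomeric forms, and the form that delivers the 2S series is used, its sense being checked on the first run.

Step 1
Reactants: 1 methyl 3-formyl-4-hydroxybenzoate; 2 4-methoxybenzyl chloride
Product: 3 methyl 3-formyl-4-[(4-methoxyphenyl)methoxy]benzoate
Conditions: K2CO3, DMF, 60 °C
Reagents that add atoms: none
Why: Williamson ether synthesis, in which the acidic phenol (ortho to the formyl group, para to the ester) is deprotonated by carbonate and displaces chloride from the activated benzylic halide by SN2, there being no other nucleophilic site.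

Step 2
Reactants: 3 methyl 3-formyl-4-[(4-methoxyphenyl)methoxy]benzoate
Product: 4 methyl 3-hydroxy-2-(4-methoxyphenyl)-2,3-dihydro-1-benzofuran-5-carboxylate (racemic, cis/trans mixture)
Conditions: hν (Pyrex-filtered medium-pressure Hg lamp or 350–365 nm LEDs), degassed MeCN (0.01 M), rt
Reagents that add atoms: none
Why: Norrish–Yang photocyclisation by δ-hydrogen abstraction, a known reaction of ortho-alkoxy and ortho-benzyloxy aryl aldehydes and ketones leading to 2,3-dihydrobenzofuran-3-ols: the n,π* excited formyl oxygen of 3 takes one hydrogen from the OCH2Ar group through a seven-membered transition state (1,6-hydrogen shift), leaving a 1,5-biradical that consists of a ketyl carbon and a benzylic carbon stabilised by its oxygen neighbour and the 4-methoxyphenyl group. Radical–radical coupling then forms the C2–C3 bond and closes the five-membered O1–C2–C3–C3a–C7a ring; the closure is a biradical recombination, so no polar exo/endo trajectory constraint applies. The new stereocentres C2 and C3 are set at the coupling, only by the conformation of the short-lived biradical, so a racemic cis/trans mixture is expected, which is acceptable because step 3 removes both centres. The step needs site selectivity in the hydrogen abstraction and intramolecular reaction ahead of bimolecular photoreduction: geometry places only the ether CH2 within reach of the formyl oxygen (both OCH3 groups are remote), its C–H bonds are among the weakest in the molecule, and high dilution in a solvent without weak C–H bonds holds back pinacol-type coupling. The ester is a photochemically silent spectator, and 4 no longer has the aryl-aldehyde chromophore, so it should be transparent to the filtered light and not be photolysed further.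

Step 3
Reactants: 4 methyl 3-hydroxy-2-(4-methoxyphenyl)-2,3-dihydro-1-benzofuran-5-carboxylate
Product: 5 methyl 2-(4-methoxyphenyl)-1-benzofuran-5-carboxylate
Conditions: TsOH·H2O (10 mol%), toluene, 80 °C
Reagents that add atoms: none
Why: Acid-catalysed dehydration (ionisation of the benzylic C3 hydroxyl, then loss of the C2 proton) is driven by formation of the aromatic furan, erases both stereocentres of 4, and leaves the methyl ester and the aryl methyl ether untouched under anhydrous catalytic acid.

Step 4
Reactants: 5 methyl 2-(4-methoxyphenyl)-1-benzofuran-5-carboxylate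
Product: 6 [2-(4-methoxyphenyl)-1-benzofuran-5-yl]methanol
Conditions: LiAlH4, THF, 0 °C to rt; then H2O, aq NaOH
Reagents that add atoms: none
Why: Hydride reduction of an aryl methyl ester to the benzylic alcohol with LiAlH4 is routine, and the benzofuran and the anisyl ether are inert to it.

Step 5
Reactants: 6 [2-(4-methoxyphenyl)-1-benzofuran-5-yl]methanol
Product: 7 2-(4-methoxyphenyl)-1-benzofuran-5-carbaldehyde
Conditions: activated MnO2 (excess), CH2Cl2, rt
Reagents that add atoms: none
Why: Activated MnO2 oxidises benzylic alcohols selectively to aldehydes without over-oxidation and should not touch the electron-rich benzofuran.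

Step 6
Reactants: 8 methyl 2-hydroxy-4-methoxybenzoate; 9 tert-butyl acetate
Product: 10 tert-butyl 3-(2-hydroxy-4-methoxyphenyl)-3-oxopropanoate
Conditions: LDA (commercial solution, 3.5 equiv), 9 (3.5 equiv), THF, −78 °C; then 8, −78 to 0 °C; aq NH4Cl
Reagents that add atoms: none
Why: Crossed Claisen condensation in which the non-enolisable salicylate ester is acylated by the lithium enolate of tert-butyl acetate used in excess (one equivalent of base is consumed by the phenol and one by the acidic product), the bulky tert-butyl ester resisting lactonisation to a 4-hydroxycoumarin.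

Step 7
Reactants: 7 2-(4-methoxyphenyl)-1-benzofuran-5-carbaldehyde; 10 tert-butyl 3-(2-hydroxy-4-methoxyphenyl)-3-oxopropanoate
Product: 11 tert-butyl 2-(2-hydroxy-4-methoxybenzoyl)-3-[2-(4-methoxyphenyl)-1-benzofuran-5-yl]prop-2-enoate (alkene geometry not defined; either isomer or the mixture is carried on)
Conditions: piperidine (20 mol%), AcOH (20 mol%), 4 Å MS, toluene, rt
Reagents that add atoms: none
Why: Knoevenagel condensation of the active methylene of the β-ketoester with the aryl aldehyde under piperidinium acetate catalysis with removal of water, the phenol being held in a hydrogen bond to the ketone and therefore expected to stay uncyclised at room temperature without strong base.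

Step 8
Reactants: 11 tert-butyl 2-(2-hydroxy-4-methoxybenzoyl)-3-[2-(4-methoxyphenyl)-1-benzofuran-5-yl]prop-2-enoate
Product: 14 (2S)-7-methoxy-2-[2-(4-methoxyphenyl)-1-benzofuran-5-yl]-2,3-dihydro-4H-chromen-4-one, via tert-butyl ester flavanone 12 (not isolated), via β-keto acid 13 (not isolated)
Conditions: 1-[3,5-bis(trifluoromethyl)phenyl]-3-(9-deoxy-epi-cinchonan-9-yl)thiourea (quinine- or quinidine-derived pseudoenantiomer giving 2S, 10 mol%), toluene, −25 °C; then TsOH·H2O, 80 °C
Reagents that add atoms: none
Why: Bifunctional-thiourea-catalysed asymmetric intramolecular oxa-Michael addition (6-endo-trig) of an alkylidene β-ketoester with one-pot acidolysis and decarboxylation is an established entry to enantioenriched flavanones, in which the thiourea binds the 1,3-dicarbonyl unit and the quinuclidine nitrogen activates the phenol so that oxygen adds to one face of the alkylidene and sets C2 as S under catalyst control, after which TsOH silences the amine and removes the activating ester from C3 as isobutene and CO2 without involving C2.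

Compound list
1 | methyl 3-formyl-4-hydroxybenzoate | COC(=O)c1ccc(O)c(C=O)c1 | starting material
2 | 4-methoxybenzyl chloride | COc1ccc(CCl)cc1 | starting material
3 | methyl 3-formyl-4-[(4-methoxyphenyl)methoxy]benzoate | COC(=O)c1ccc(OCc2ccc(OC)cc2)c(C=O)c1 | intermediate
4 | methyl 3-hydroxy-2-(4-methoxyphenyl)-2,3-dihydro-1-benzofuran-5-carboxylate (racemic, cis/trans mixture) | COC(=O)c1ccc2OC(c3ccc(OC)cc3)C(O)c2c1 | intermediate
5 | methyl 2-(4-methoxyphenyl)-1-benzofuran-5-carboxylate | COC(=O)c1ccc2oc(-c3ccc(OC)cc3)cc2c1 | intermediate
6 | [2-(4-methoxyphenyl)-1-benzofuran-5-yl]methanol | OCc1ccc2oc(-c3ccc(OC)cc3)cc2c1 | intermediate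
7 | 2-(4-methoxyphenyl)-1-benzofuran-5-carbaldehyde | O=Cc1ccc2oc(-c3ccc(OC)cc3)cc2c1 | intermediate
8 | methyl 2-hydroxy-4-methoxybenzoate | COC(=O)c1ccc(OC)cc1O | starting material
9 | tert-butyl acetate | CC(=O)OC(C)(C)C | starting material
10 | tert-butyl 3-(2-hydroxy-4-methoxyphenyl)-3-oxopropanoate | COc1ccc(C(=O)CC(=O)OC(C)(C)C)c(O)c1 | intermediate
11 | tert-butyl 2-(2-hydroxy-4-methoxybenzoyl)-3-[2-(4-methoxyphenyl)-1-benzofuran-5-yl]prop-2-enoate (alkene geometry not defined) | COc1ccc(C(=O)C(=Cc2ccc3oc(-c4ccc(OC)cc4)cc3c2)C(=O)OC(C)(C)C)c(O)c1 | intermediate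
12 | tert-butyl (2S)-7-methoxy-2-[2-(4-methoxyphenyl)-1-benzofuran-5-yl]-4-oxo-3,4-dihydro-2H-chromene-3-carboxylate (C3 not defined; keto epimers and enol) | COc1ccc(-c2cc3cc([C@@H]4C(C(=O)OC(C)(C)C)C(=O)c5ccc(OC)cc5O4)ccc3o2)cc1 | intermediate
13 | (2S)-7-methoxy-2-[2-(4-methoxyphenyl)-1-benzofuran-5-yl]-4-oxo-3,4-dihydro-2H-chromene-3-carboxylic acid (C3 not defined) | COc1ccc(-c2cc3cc([C@@H]4C(C(=O)O)C(=O)c5ccc(OC)cc5O4)ccc3o2)cc1 | intermediate
14 | (2S)-7-methoxy-2-[2-(4-methoxyphenyl)-1-benzofuran-5-yl]-2,3-dihydro-4H-chromen-4-one | COc1ccc(-c2cc3cc([C@@H]4CC(=O)c5ccc(OC)cc5O4)ccc3o2)cc1 | target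

Total step count: 8. Longest linear sequence: 7 (steps 1, 2, 3, 4, 5, 7 and 8, from compound 1); step 6 is a one-step side branch.

Steps most likely to fail

Step 2. The photocyclisation may be inefficient if the electron-rich anisyl ring quenches the excited aldehyde by charge transfer. Bimolecular photoreduction or pinacol-type coupling of the aldehyde may also compete. The fallback makes the same C2–C3 bond as an alkene by an intramolecular Wittig reaction; it sets out from 1 and comes back at 5. Chemoselective borohydride reduction of the formyl group of 1 (NaBH4, MeOH, 0 °C) would give methyl 4-hydroxy-3-(hydroxymethyl)benzoate F1. Triphenylphosphine hydrobromide in hot acetonitrile would convert this into {[2-hydroxy-5-(methoxycarbonyl)phenyl]methyl}triphenylphosphonium bromide F2. With 4-methoxybenzoyl chloride and triethylamine in refluxing toluene the phenol would be acylated to {[5-(methoxycarbonyl)-2-(4-methoxybenzoyloxy)phenyl]methyl}triphenylphosphonium bromide F3, which is not isolated. Its ylide would close onto the aryl ester carbonyl and give 5 directly.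

Step 8. Facial selectivity may be insufficient, or enantiopurity may erode through reversible ring opening (retro-oxa-Michael reaction) during the warm acidic decarboxylation, which the electron-rich 2-aryl group favours. The fallback replaces asymmetric catalysis by a racemic synthesis with resolution; it sets out from 7 and comes back at 14. Claisen–Schmidt condensation of 7 with commercial paeonol, 1-(2-hydroxy-4-methoxyphenyl)ethanone (KOH, EtOH, rt), would give (E)-1-(2-hydroxy-4-methoxyphenyl)-3-[2-(4-methoxyphenyl)-1-benzofuran-5-yl]prop-2-en-1-one F4. Sodium acetate in refluxing ethanol would cyclise this chalcone, with recycling of unreacted material, to racemic 7-methoxy-2-[2-(4-methoxyphenyl)-1-benzofuran-5-yl]-2,3-dihydro-4H-chromen-4-one F5. Preparative chromatography on a chiral stationary phase would then deliver 14. The separated (2R)-7-methoxy-2-[2-(4-methoxyphenyl)-1-benzofuran-5-yl]-2,3-dihydro-4H-chromen-4-one F6 would be racemised with base through the ring-opened chalcone and resubmitted.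

Step 6. Acylation may be sluggish because the salicylate is deactivated as its phenoxide and by the para methoxy group, so self-condensation of the acetate enolate may win. The fallback removes the phenoxide by temporary protection; it sets out from 8 and comes back at 10. O-Benzylation of 8 (BnBr, K2CO3, DMF) would give methyl 2-(benzyloxy)-4-methoxybenzoate F7. Claisen condensation with the lithium enolate of 9 (2.2 equiv, THF, −78 to 0 °C) would give tert-butyl 3-[2-(benzyloxy)-4-methoxyphenyl]-3-oxopropanoate F8. Hydrogenolysis (H2, Pd/C, EtOAc, rt) would then release 10.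

Further compounds
F1 | step 2 | methyl 4-hydroxy-3-(hydroxymethyl)benzoate | COC(=O)c1ccc(O)c(CO)c1
F2 | step 2 | {[2-hydroxy-5-(methoxycarbonyl)phenyl]methyl}triphenylphosphonium bromide | COC(=O)c1ccc(O)c(C[P+](c2ccccc2)(c2ccccc2)c2ccccc2)c1.[Br-]
F3 | step 2 | {[5-(methoxycarbonyl)-2-(4-methoxybenzoyloxy)phenyl]methyl}triphenylphosphonium bromide | COC(=O)c1ccc(OC(=O)c2ccc(OC)cc2)c(C[P+](c2ccccc2)(c2ccccc2)c2ccccc2)c1.[Br-]
F4 | step 8 | (E)-1-(2-hydroxy-4-methoxyphenyl)-3-[2-(4-methoxyphenyl)-1-benzofuran-5-yl]prop-2-en-1-one | COc1ccc(C(=O)/C=C/c2ccc3oc(-c4ccc(OC)cc4)cc3c2)c(O)c1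
F5 | step 8 | racemic 7-methoxy-2-[2-(4-methoxyphenyl)-1-benzofuran-5-yl]-2,3-dihydro-4H-chromen-4-one | COc1ccc(-c2cc3cc(C4CC(=O)c5ccc(OC)cc5O4)ccc3o2)cc1
F6 | step 8 | (2R)-7-methoxy-2-[2-(4-methoxyphenyl)-1-benzofuran-5-yl]-2,3-dihydro-4H-chromen-4-one | COc1ccc(-c2cc3cc([C@H]4CC(=O)c5ccc(OC)cc5O4)ccc3o2)cc1
F7 | step 6 | methyl 2-(benzyloxy)-4-methoxybenzoate | COC(=O)c1ccc(OC)cc1OCc1ccccc1
F8 | step 6 | tert-butyl 3-[2-(benzyloxy)-4-methoxyphenyl]-3-oxopropanoate | COc1ccc(C(=O)CC(=O)OC(C)(C)C)c(OCc2ccccc2)c1
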